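Late in this flask's run, the question is how small a remainder of starting material the partner can still reach, and how much time the idle adduct costs on the way.

    starting material + partner → intermediate + released group (k1 = 0.076 M⁻¹ min⁻¹)
    intermediate ⇌ target (K2 = 1.1, k2 = 0.025 min⁻¹)
    intermediate ⇌ isomer of the product (K3 = 14, k3 = 0.014 min⁻¹)
    partner + released group ⇌ idle adduct, settled at all times (K4 = 31 M⁻¹)
    scavenger + released group → scavenged by-product (k5 = 1.7 M⁻¹ min⁻¹)

starting material 0.10 M; partner 0.150 M; scavenger 0.150 M; time 15 h

- amounts and yields of released group count idle adduct too
- run time (flask): 15 h

- part of the starting material that has reacted at 15 h
- share of the unused partner that is free and not bound as idle adduct, at 15 h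

1. The first step uses starting material and partner one for one, so the partner excess stays constant. The excess exponent, meaning charge difference times first-step rate constant times time, is 3.42 in this flask. Integrating the second-order rate with both reagents running down gives 98.9% reacted. Bound partner does not react, so this is the bound from above.

2. At the charged concentrations, the half-life of free released group by scavenging is shorter than that of starting material by the first step: 2.7 min against 1.0 h. So [released group] is taken to stay near its steady value. Free partner, charged equal to scavenger, runs at or below [scavenger], which puts [released group] at about first-step constant times [starting material] over scavenging constant, at most 0.00447 M. Free partner then stays above 87.8% of unused partner. Scaling the exponent by that share gives the bound from below, 98.3%.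

3. Integrating the lost share over the run gives a lost time: adduct constant over scavenging constant, times the logarithm of partner charge over excess, or 20.0 min. My reckoning is therefore 98.8% reacted, and the remainder implies a free share of 99.8%.

4. The forecast gives 98.8% and 99.8%, to be set beside the bracket of 98.3% to 98.9% reacted, and holds that “the intermediate's isomerisation steps affect neither answer”.

5. This flask gives 98.8% and 99.8%. With exponent 3.42, its starting material, the limiting reagent, stands at 1.20%.

A neighbouring flask charged with 0.40 M of starting material reverses the excess. Its exponent is 17.1, larger than in the first flask, and the free-share bound of 64.3% still leaves 11.0. The closed form then reduces to partner charge over starting-material charge, 37.5%. In that neighbouring flask, partner stands at 0% and 37.5% of the starting material has reacted.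

(The rate constants were chosen freely; the flask was simulated.)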